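**Retrosynthetic overview**
- 18 ⇒ 17: the target is the mono-opened hydroxy acid of a C2-symmetric 6,6'-bichromanone bis-γ-lactone (both halves 2S,9R,10S), so one lactone is saponified last.
- 17 ⇒ 12 + 2 × 13: in each half C2–C3 and C4–C4a are cut together; forward, a two-directional formal [4+2] annulation of an aryl oxocarbenium ion with ethoxyacetylene (a ketene equivalent) closes both pyranone rings at once.
- Enabling feature: on each benzene ring the ether oxygen O1 (on C8a) has a free ortho carbon C4a flanked by the C5 oxygen, so O1-bound C2 at the ketal oxidation level gives a cationic 2-oxadiene C4a=C8a–O1=C2; C8 is blocked by Br and C6 by the biaryl bond.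
- 12 ⇒ 7 + 2 × 10 (Felkin–Anh aldol/lactonisation sets C9 next to chiral-pool C10); 7 ⇒ biaryl diol 4 + glyoxylate cation equivalent 6; 4 ⇒ 1 (homocoupling, then bromination).
- Ring order: biaryl bond, then the two γ-lactones, then both pyranone rings (key step); Br and O-methyl groups are removed afterwards.

Key step: step 7

Remark: chromanone numbering (O1, C2, C3, C4, C4a, C5–C8, C8a) is used, the lactone carbon bonded to C2 is called C9 and the methyl-bearing carbon C10; half ester 8 is taken as a commercial product of asymmetric itaconate hydrogenation.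

Step 1
Reactants: 1 4-bromo-3-methoxyphenol (two molecules)
Product: 3 2,2'-dimethoxy-[1,1'-biphenyl]-4,4'-diol, via pinacol boronate 2 (not isolated)
Conditions: B2pin2 (0.5 equiv), KOAc, Pd(dppf)Cl2 (cat.), 1,4-dioxane, 90 °C; then aq K2CO3, 90 °C
Reagents that add atoms: none
Why: One-pot Miyaura borylation/Suzuki–Miyaura homocoupling joins two molecules of 1 at the carbon para to the free phenol, giving the symmetric biaryl with both future O1 hydroxyls free and both future C5 oxygens masked as methyl ethers.

Step 2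
Reactants: 3 2,2'-dimethoxy-[1,1'-biphenyl]-4,4'-diol
Product: 4 5,5'-dibromo-2,2'-dimethoxy-[1,1'-biphenyl]-4,4'-diol
Conditions: N-bromosuccinimide (2.0 equiv), MeCN, 0 °C
Reagents that add atoms: N-bromosuccinimide, O=C1CCC(=O)N1Br
Why: Electrophilic aromatic bromination of the phenol should go ortho to OH and para to OMe (the unhindered activated site), which places the blocking group on the future C8/C8' and leaves only the future C4a/C4a' free next to the ether oxygen.

Step 3
Reactants: 5 methyl 2-(methylthio)acetate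
Product: 6 methyl 2-chloro-2-(methylthio)acetate (racemic)
Conditions: N-chlorosuccinimide, CH2Cl2, 0 °C to rt; used crude
Reagents that add atoms: N-chlorosuccinimide, O=C1CCC(=O)N1Cl
Why: α-Chlorination of a sulfide with N-chlorosuccinimide (chlorosulfonium/Pummerer-type pathway) gives the α-chloro sulfide, a glyoxylate cation equivalent.

Step 4
Reactants: 4 5,5'-dibromo-2,2'-dimethoxy-[1,1'-biphenyl]-4,4'-diol; 6 methyl 2-chloro-2-(methylthio)acetate (2.4 equiv)
Product: 7 dimethyl 2,2'-[(5,5'-dibromo-2,2'-dimethoxy-[1,1'-biphenyl]-4,4'-diyl)bis(oxy)]bis[2-(methylthio)acetate] (stereoisomer mixture at the two O,S-acetal carbons)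
Conditions: K2CO3, DMF, 0 °C to rt
Reagents that add atoms: none
Why: Williamson-type O-alkylation of the two phenoxides by the α-chloro sulfide (SN1-like through the thionium ion) gives the O,S-acetal; its new centres are formed without control, which is irrelevant because they are deprotonated in step 6.

Step 5
Reactants: 8 (2S)-4-methoxy-2-methyl-4-oxobutanoic acid
Product: 10 methyl (3S)-3-methyl-4-oxobutanoate, via acid chloride 9 (not isolated)
Conditions: (COCl)2, DMF (cat.), CH2Cl2, 0 °C to rt; then H2 (1 atm), Pd/BaSO4, 2,6-lutidine, THF, rt; used at once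
Reagents that add atoms: none
Why: Acid chloride formation followed by Rosenmund reduction (the classical access to β-carbomethoxy aldehydes) should give the aldehyde without touching the methyl ester, and the α-stereocentre is not enolised under these near-neutral conditions.

Step 6
Reactants: 7 bis(O,S-acetal); 10 methyl (3S)-3-methyl-4-oxobutanoate (2.6 equiv)
Product: 12 dimethyl 2,2'-[(5,5'-dibromo-2,2'-dimethoxy-[1,1'-biphenyl]-4,4'-diyl)bis(oxy)]bis{2-[(2R,3S)-3-methyl-5-oxooxolan-2-yl]-2-(methylthio)acetate} (epimer mixture at the two thioketal carbons), via bis-aldol hydroxy ester 11 (not isolated)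
Conditions: LiN(SiMe3)2 (2.2 equiv), THF, −78 °C; then 10, −78 to −20 °C; AcOH
Reagents that add atoms: none
Why: Aldol addition of the fully substituted lithium ester enolate to the α-methyl aldehyde should follow the Felkin–Anh model (attack anti to the CH2CO2Me group), setting C9 as R syn to the C10 methyl, and the lithium aldolate lactonises onto the γ-ester to give the 4,5-cis lactone; the thioketal carbons form as a mixture that is erased in step 7.

Step 7
Reactants: 12 bis(O-aryl S-methyl ketal) bis-lactone; 13 ethoxyacetylene (excess)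
Product: 15 dimethyl (2S,2'S)-8,8'-dibromo-5,5'-dimethoxy-2,2'-bis[(2R,3S)-3-methyl-5-oxooxolan-2-yl]-4,4'-dioxo-[6,6'-bichromane]-2,2'-dicarboxylate, via bis-4-ethoxychromene 14 (not isolated)
Conditions: MeOTf, 2,6-di-tert-butyl-4-methylpyridine, 4 Å MS, CH2Cl2, −20 °C to rt; then 1 M HCl, THF, rt
Reagents that add atoms: water, O
Why: Proposed new method: S-methylation of each SMe group by MeOTf and loss of dimethyl sulfide should give the ester-substituted aryl oxocarbenium ion (the cationic 2-oxadiene C4a=C8a–O1=C2), the terminal carbon of ethoxyacetylene adds to C2 to give an ethoxyketenium ion, and C4a attacks its sp carbon before the hindered pyridine takes the proton, so C2–C3 and C4–C4a form in one stepwise formal [4+2] annulation on each half, and acid hydrolysis of the enol ether then gives the ketone. The closest known reaction types are the oxa-Povarov reaction of aryl oxocarbenium ions with alkenes and alkynes, the activation of sialyl-type thioglycosides (anomeric carbon bearing CO2Me) by methylating thiophiles, and Friedel–Crafts capture of ketenium or keteniminium ions formed from ynol ethers and ynamides. Each pyran ring closes by 6-exo-dig attack of the arene carbon C4a on the ketenium carbon C4. C2 is set by the neighbouring lactone centre C9 under polar Felkin–Anh control: the alkyne should approach anti to the C9–O bond with C10 turned toward O1, which gives 2S from 9R. The step needs ortho-regioselectivity (C4a, not C8), secured by the bromine on C8 and the biaryl bond on C6, and ionisation of C–S rather than C–OAr, secured by the soft, sulfur-selective methylating agent.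

Step 8
Reactants: 15 8,8'-dibromo bis(5-methoxychromanone) bis-lactone
Product: 16 dimethyl (2S,2'S)-5,5'-dimethoxy-2,2'-bis[(2R,3S)-3-methyl-5-oxooxolan-2-yl]-4,4'-dioxo-[6,6'-bichromane]-2,2'-dicarboxylate
Conditions: H2 (1 atm), 10% Pd/C, NaOAc, EtOAc/MeOH, rt
Reagents that add atoms: none
Why: Catalytic hydrogenolysis of the two aryl C–Br bonds removes the blocking groups, with NaOAc buffering the HBr so that the lactones, the ketones and C2 are left alone.

Step 9
Reactants: 16 bis(5-methoxychromanone) bis-lactone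
Product: 17 dimethyl (2S,2'S)-5,5'-dihydroxy-2,2'-bis[(2R,3S)-3-methyl-5-oxooxolan-2-yl]-4,4'-dioxo-[6,6'-bichromane]-2,2'-dicarboxylate
Conditions: BCl3, CH2Cl2, −78 to 0 °C; then H2O
Reagents that add atoms: none
Why: Chelation-assisted ether cleavage: BCl3 binds the C4 carbonyl and should cleave only the peri methoxy groups on C5/C5', leaving the methyl esters and lactones intact.

Step 10
Reactants: 17 C2-symmetric bis(5-hydroxychromanone) bis-lactone
Product: 18 (3S,4R)-4-hydroxy-4-[(2S)-5-hydroxy-6-{(2S)-5-hydroxy-2-(methoxycarbonyl)-2-[(2R,3S)-3-methyl-5-oxooxolan-2-yl]-4-oxochroman-6-yl}-2-(methoxycarbonyl)-4-oxochroman-2-yl]-3-methylbutanoic acid (target, CNP0517857.1)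
Conditions: LiOH (3 equiv, two taken up by the phenols), THF/H2O, 0 °C; AcOH to pH 5; acid separated from 17 by bicarbonate extraction
Reagents that add atoms: lithium hydroxide, [Li+].[OH-]
Why: Saponification of one of the two equivalent γ-lactones (a statistical desymmetrisation by acyl–oxygen cleavage, the hindered tertiary methyl esters being much slower) and mild acidification should give the mono hydroxy acid without touching any stereocentre, while recovered 17 and acid-relactonised diacid are recycled.

**Compound list**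
1 | 4-bromo-3-methoxyphenol | COc1cc(O)ccc1Br | starting material
2 | 3-methoxy-4-(4,4,5,5-tetramethyl-1,3,2-dioxaborolan-2-yl)phenol | COc1cc(O)ccc1B1OC(C)(C)C(C)(C)O1 | intermediate
3 | 2,2'-dimethoxy-[1,1'-biphenyl]-4,4'-diol | COc1cc(O)ccc1-c1ccc(O)cc1OC | intermediate
4 | 5,5'-dibromo-2,2'-dimethoxy-[1,1'-biphenyl]-4,4'-diol | COc1cc(O)c(Br)cc1-c1cc(Br)c(O)cc1OC | intermediate
5 | methyl 2-(methylthio)acetate | CSCC(=O)OC | starting material
6 | methyl 2-chloro-2-(methylthio)acetate (racemic) | CSC(Cl)C(=O)OC | intermediate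
7 | dimethyl 2,2'-[(5,5'-dibromo-2,2'-dimethoxy-[1,1'-biphenyl]-4,4'-diyl)bis(oxy)]bis[2-(methylthio)acetate] (acetal carbons unassigned) | COC(=O)C(SC)Oc1cc(OC)c(cc1Br)-c1cc(Br)c(OC(SC)C(=O)OC)cc1OC | intermediate
8 | (2S)-4-methoxy-2-methyl-4-oxobutanoic acid | COC(=O)C[C@H](C)C(=O)O | starting material
9 | methyl (3S)-4-chloro-3-methyl-4-oxobutanoate | COC(=O)C[C@H](C)C(Cl)=O | intermediate
10 | methyl (3S)-3-methyl-4-oxobutanoate | COC(=O)C[C@H](C)C=O | intermediate
11 | tetramethyl 2,2'-[(5,5'-dibromo-2,2'-dimethoxy-[1,1'-biphenyl]-4,4'-diyl)bis(oxy)]bis[(3R,4S)-3-hydroxy-4-methyl-2-(methylthio)hexanedioate] (thioketal carbons unassigned) | COC(=O)C(SC)(Oc1cc(OC)c(cc1Br)-c1cc(Br)c(OC(SC)(C(=O)OC)[C@H](O)[C@@H](C)CC(=O)OC)cc1OC)[C@H](O)[C@@H](C)CC(=O)OC | intermediate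
12 | dimethyl 2,2'-[(5,5'-dibromo-2,2'-dimethoxy-[1,1'-biphenyl]-4,4'-diyl)bis(oxy)]bis{2-[(2R,3S)-3-methyl-5-oxooxolan-2-yl]-2-(methylthio)acetate} (thioketal carbons unassigned) | COC(=O)C(SC)(Oc1cc(OC)c(cc1Br)-c1cc(Br)c(OC(SC)(C(=O)OC)[C@@H]2OC(=O)C[C@@H]2C)cc1OC)[C@@H]1OC(=O)C[C@@H]1C | intermediate
13 | ethoxyacetylene | C#COCC | starting material
14 | dimethyl (2S,2'S)-8,8'-dibromo-4,4'-diethoxy-5,5'-dimethoxy-2,2'-bis[(2R,3S)-3-methyl-5-oxooxolan-2-yl]-2H,2'H-[6,6'-bichromene]-2,2'-dicarboxylate | COC(=O)[C@@]1([C@@H]5OC(=O)C[C@@H]5C)C=C(OCC)c2c(c(Br)cc(-c3cc(Br)c4c(c3OC)C(OCC)=C[C@@](C(=O)OC)([C@@H]3OC(=O)C[C@@H]3C)O4)c2OC)O1 | intermediate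
15 | dimethyl (2S,2'S)-8,8'-dibromo-5,5'-dimethoxy-2,2'-bis[(2R,3S)-3-methyl-5-oxooxolan-2-yl]-4,4'-dioxo-[6,6'-bichromane]-2,2'-dicarboxylate | COC(=O)[C@@]1([C@@H]5OC(=O)C[C@@H]5C)CC(=O)c2c(c(Br)cc(-c3cc(Br)c4c(c3OC)C(=O)C[C@@](C(=O)OC)([C@@H]3OC(=O)C[C@@H]3C)O4)c2OC)O1 | intermediate
16 | dimethyl (2S,2'S)-5,5'-dimethoxy-2,2'-bis[(2R,3S)-3-methyl-5-oxooxolan-2-yl]-4,4'-dioxo-[6,6'-bichromane]-2,2'-dicarboxylate | COC(=O)[C@@]1([C@@H]5OC(=O)C[C@@H]5C)CC(=O)c2c(ccc(-c3ccc4c(c3OC)C(=O)C[C@@](C(=O)OC)([C@@H]3OC(=O)C[C@@H]3C)O4)c2OC)O1 | intermediate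
17 | dimethyl (2S,2'S)-5,5'-dihydroxy-2,2'-bis[(2R,3S)-3-methyl-5-oxooxolan-2-yl]-4,4'-dioxo-[6,6'-bichromane]-2,2'-dicarboxylate | COC(=O)[C@@]1([C@@H]5OC(=O)C[C@@H]5C)CC(=O)c2c(ccc(-c3ccc4c(c3O)C(=O)C[C@@](C(=O)OC)([C@@H]3OC(=O)C[C@@H]3C)O4)c2O)O1 | intermediate
18 | (3S,4R)-4-hydroxy-4-[(2S)-5-hydroxy-6-{(2S)-5-hydroxy-2-(methoxycarbonyl)-2-[(2R,3S)-3-methyl-5-oxooxolan-2-yl]-4-oxochroman-6-yl}-2-(methoxycarbonyl)-4-oxochroman-2-yl]-3-methylbutanoic acid | COC(=O)[C@@]1([C@H](O)[C@@H](C)CC(=O)O)CC(=O)c2c(ccc(-c3ccc4c(c3O)C(=O)C[C@@](C(=O)OC)([C@@H]3OC(=O)C[C@@H]3C)O4)c2O)O1 | target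

**Step count**
Total: 10 steps. Longest linear sequence: 8 steps (1, 2, 4, 6, 7, 8, 9, 10); steps 3 and 5 make the side fragments.

**Steps most likely to fail**

Step 7 (key step, proposed method). The ethoxyketenium ion may be intercepted before the Friedel–Crafts closure, either by triflate or dimethyl sulfide or by closure through O1 to an oxetenium ion (alkyne–oxocarbenium metathesis). The oxocarbenium ion may also lose the C9 proton, and facial control at C2 may be weaker than the Felkin–Anh model suggests. The fallback separates the two bond formations and uses known reaction types. It sets out from 12: the same S-methylative ionisation is run with ketene bis(trimethylsilyl) acetal as a strong nucleophile (Mukaiyama-type addition to a thioketal-derived oxocarbenium ion, as in C-glycosidation of thioglycosides). After aqueous work-up this should give 3,3'-[(5,5'-dibromo-2,2'-dimethoxy-[1,1'-biphenyl]-4,4'-diyl)bis(oxy)]bis{(3S)-4-methoxy-3-[(2R,3S)-3-methyl-5-oxooxolan-2-yl]-4-oxobutanoic acid} F1. Cyclodehydration of F1 with Eaton's reagent (P2O5 in MeSO3H), the standard closure of 3-aryloxypropanoic acids to chroman-4-ones and again directed to C4a by the C8 bromine, returns to the route at 15.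

Step 6. Facial selectivity in the addition of the hindered enolate to the α-methyl aldehyde may be poor. Retro-aldol cleavage or displacement of aryloxide by the aldolate may occur before lactonisation, and the aldehyde may epimerise. The fallback replaces substrate control by reagent control and sets out from 7 and acid chloride 9. C-acylation of the lithium enolate of 7 with 9 should give tetramethyl 2,2'-[(5,5'-dibromo-2,2'-dimethoxy-[1,1'-biphenyl]-4,4'-diyl)bis(oxy)]bis[(4S)-4-methyl-2-(methylthio)-3-oxohexanedioate] F2. CBS reduction of F2 with (S)-2-methyl-CBS-oxazaborolidine and BH3·SMe2, the quaternary thioketal carbon acting as the large group, should set C9 as R. This returns to the route at hydroxy ester 11, which is lactonised with PPTS to 12.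

Step 10. Over-hydrolysis to the diacid, base-triggered retro-oxa-Michael opening of the pyranone (scrambling of C2) and relactonisation on acidification can all erode the mono acid. The fallback sets out from 17 and arrives directly at 18 by biocatalytic mono-hydrolysis with pig liver esterase at pH 7 to 7.5 (phosphate buffer/DMSO, pH-stat). The anionic mono acid should be a poor substrate for the enzyme, so the reaction should stop after one lactone, and the neutral pH avoids enolate chemistry; this fallback makes no new compound (F0).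

Further compounds
F1 | step 7 | 3,3'-[(5,5'-dibromo-2,2'-dimethoxy-[1,1'-biphenyl]-4,4'-diyl)bis(oxy)]bis{(3S)-4-methoxy-3-[(2R,3S)-3-methyl-5-oxooxolan-2-yl]-4-oxobutanoic acid} | COC(=O)[C@@](Oc1cc(OC)c(cc1Br)-c1cc(Br)c(O[C@@](C(=O)OC)(CC(=O)O)[C@@H]2OC(=O)C[C@@H]2C)cc1OC)([C@@H]1OC(=O)C[C@@H]1C)CC(=O)O
F2 | step 6 | tetramethyl 2,2'-[(5,5'-dibromo-2,2'-dimethoxy-[1,1'-biphenyl]-4,4'-diyl)bis(oxy)]bis[(4S)-4-methyl-2-(methylthio)-3-oxohexanedioate] (thioketal carbons unassigned) | COC(=O)C(SC)(Oc1cc(OC)c(cc1Br)-c1cc(Br)c(OC(SC)(C(=O)OC)C(=O)[C@@H](C)CC(=O)OC)cc1OC)C(=O)[C@@H](C)CC(=O)OC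
F0 | step 10 | none | none
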